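**Blue's leftover.** Blue, one of the earlier flasks of starting material and partner with capture agent present, ends with 71.5% of its starting material charge not in target. Yet its last readings, 28.7% and 28.5%, stand flat at a scatter of 0.3 percentage points. So blue is better watched from its other charge, partner, which looks like the limiting reagent. Blue turned 0.456 of its partner charge into target by 5.0 h; call this fraction the partner yield.

| flask | starting material | partner | capture agent | temperature | remark | time |
|---|---|---|---|---|---|---|
| green | 0.50 M | 0.52 M | 0.15 M | 45 °C | run made earlier |  |
| violet | 0.50 M | 1.1 M | 0.15 M | 60 °C | run made earlier |  |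
| teal | 0.50 M | 1.5 M | 0.15 M | 45 °C | run made earlier |  |
| blue | 0.80 M | 0.50 M | 0.15 M | 60 °C | run made earlier |  |
| south-east | 0.50 M | 0.500 M | 0.150 M | 60 °C |  | 5.0 h |
| east | 1.0 M | 2.00 M | 0.150 M | 60 °C |  | 5.0 h |

| run | time / h | target / % |
|---|---|---|
| green | 0.833 | 0.3 |
| green | 2.00 | 2.2 |
| green | 3.00 | 5.1 |
| green | 5.00 | 13.5 |
| green | 10.0 | 29.9 |
| violet | 1.00 | 18.8 |
| violet | 2.00 | 41.1 |
| violet | 3.00 | 54.9 |
| violet | 4.00 | 63.2 |
| violet | 5.00 | 68.7 |
| teal | 2.00 | 5.1 |
| teal | 4.00 | 18.4 |
| teal | 6.00 | 30.0 |
| teal | 8.00 | 39.5 |
| teal | 10.0 | 48.3 |
| blue | 0.417 | 1.9 |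
| blue | 1.33 | 15.2 |
| blue | 2.50 | 25.1 |
| blue | 4.00 | 28.7 |
| blue | 5.00 | 28.5 |

(standard deviation of a reading: 0.3 percentage points)

- the analysis behind the earlier runs scatters by 0.3 percentage points, standard deviation

1. the winner by amount of target, in percent of the starting material charged; "neither" if no more than 2 percentage points parts them (south-east / east / neither)
2. how much target is there at the end, in percent of the starting material charged: south-east
3. how much target is there at the end, in percent of the starting material charged: east

**First estimate.** Blue's partner yield put on south-east gives 45.6% of the starting material. The objection is that blue carried 0.625 partner per starting material and south-east carries 1.00. Violet, at 2.20, shows what that ratio can do: its partner yield is 0.312, less than blue's. One yield will not serve both asked flasks.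

**A better line.** Violet is still gaining 5.5 points in its last hour, so its yield is no ceiling. But blue, violet and both asked flasks are read at 5.0 h and 60 °C, so the comparison holds at one moment. Green and teal ran at 45 °C and stay out. A straight line through blue and violet loses 0.0913 of partner yield per unit of ratio. South-east then has a partner yield of 0.422, which is 42.2% of its starting material. East has 0.331, which is 66.1%. The remaining doubt is that the line has two points and east's charges stand above violet's, which no earlier run tests. Still, this line's gap of 24 points clears the margin of 2 points, so east should win.

**The forecast.** The forecast names east, with 42% for south-east and 80% for east: “Partner is therefore limiting”.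

**The flask.** South-east ends at 42.6% and east at 67.0%, so east wins.

    starting material ⇌ open intermediate (K = 7.12, k = 1.07 × 10⁻⁴ /s, Ea = 93.0 kJ/mol, ΔH = −50.0 kJ/mol)
    partner → second intermediate (k = 1.57 × 10⁻⁴ /s, Ea = 115 kJ/mol)
    open intermediate + second intermediate → target (k = 0.00273 /M/s, Ea = 61.0 kJ/mol)
    2 second intermediate → homo product (k = 2.50 × 10⁻⁴ /M/s, Ea = 89.0 kJ/mol)
    partner → decomposed reagent (k = 1.54 × 10⁻⁴ /s, Ea = 108 kJ/mol)
    second intermediate + capture agent → trapped intermediate (k = 1.06 × 10⁻⁴ /M/s, Ea = 64.0 kJ/mol)
    (constants at 60 °C)

**Partner yield.** South-east's partner yield comes to 0.426 and east's to 0.335, both below blue's 0.456. East stands above south-east mainly through its larger partner charge: east without that difference in partner ends at 23.4%, against 67.0% as charged. The neighbour flask, south-east with 0.20 M of starting material, lies on the line at 0.285 and ends with a partner yield of 0.266, which is 66.5% of its starting material.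

(The readings come from a simulation on assumed constants, and the scatter is random.)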